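The runs come from a simulation with constants of no real substance; the scatter is artificial.

The question was how much target stands in the flask at 25 min and which change raises it most, so I turned it round: for feeding more solid substrate into solution to be useless, the solution had to stand at its solubility and the solid readings had to lie flat.

| flask | solid substrate | gas phase | protic impurity | remark | time |
|---|---|---|---|---|---|
| Saturday's | 0.35 M | 200 mM (held) | 0.070 M | the very flask that is asked about, followed so far |  |
| Monday's | 0.35 M | 200 mM (held) | 0.035 M | run made earlier |  |
| flask | 0.35 M | 200 mM (held) | 0.0700 M |  | 25 min |

Saturday's run (percent of the solid substrate charged)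

| time / s | target / % | solid substrate / % |
|---|---|---|
| 15.0 | 0.9 | 98.7 |
| 30.0 | 0.5 | 98.4 |
| 50.0 | 0 | 97.7 |
| 60.0 | 0 | 98.3 |
| 80.0 | 0.7 | 97.4 |
| 90.0 | 0 | 96.2 |
| 120 | 0 | 95.8 |

Monday's run (percent of the solid substrate charged)

| time / min | target / % | solid substrate / % |
|---|---|---|
| 4.00 | 0.5 | 91.9 |
| 8.00 | 3.2 | 84.3 |
| 10.0 | 4.5 | 79.9 |
| 15.0 | 7.3 | 70.8 |
| 20.0 | 12.4 | 61.8 |
| 25.0 | 15.6 | 53.4 |

(readings scatter by 0.5 percentage points)

- solid substrate is a solid; its amount is given per volume of the solution
- at the start none of the gas is dissolved
- the numbers in the tables scatter with a standard deviation of 0.5 percentage points
- candidate steps: solid substrate <-> starting material; starting material + protic impurity -> quenched substrate; gas phase <-> dissolved gas; starting material + dissolved gas -> target; starting material -> side product; target <-> isomer of the product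
- at the start none of the solid substrate is in solution

- violet: doubling the solubility of the solid substrate, all else as stated
- grey: doubling the transfer coefficient of the gas phase, all else as stated
- teal: doubling the dissolution coefficient of the solid substrate, all else as stated
- green: doubling the saturation concentration of gas phase, all else as stated

* the target standing at 25 min, as a percentage of the solid substrate charged
* the change that raises the amount of target at 25 min, in percent of the solid substrate charged most ("none" if none brings more than 2 percentage points) (violet / grey / teal / green / none)
* amount of target at 25 min, in percent of the solid substrate charged, after green

On Monday's run, the fraction of the charge dissolving per minute was 0.0201 /min up to 10.0 min and 0.0174 /min between 15.0 min and 25.0 min. The solid had meanwhile fallen to 53.4%, so I treated dissolving as zero order in the solid and let the dissolved starting material set its pace through the gap to solubility. One minus the late-to-early ratio reads 0.134, with the scatter of the readings in it: this is the saturation share, the part of the solubility already taken up. Saturday's run, with twice the impurity, began at 0.0210 /min, so I carried Monday's share over to the flask. Doubling the solubility then multiplies the gap by 2.16, slightly more than the factor of 2 from doubling the dissolution coefficient. I chose violet and expected the flask below Monday's 15.6%.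

The forecast gave 11.5%, violet, and 16% after green, holding “so dissolution is near zero order and far from saturation”.

The flask gives 13.7%, less than Monday, and 19.9% after green; violet adds 16 percentage points, more than teal's 12 points.

    solid substrate ⇌ starting material, rate k1*(cs1 - [starting material]) while solid is left; crystals form when [starting material] > cs1 (solubility = 0.300 M, k = 0.0250 /min)
    starting material + protic impurity → quenched substrate (k = 1.10 /M/min)
    gas phase ⇌ dissolved gas, rate k3*(csat - [dissolved gas]) (kL = 4.60 /min)
    starting material + dissolved gas → target (k = 0.410 /M/min)
    starting material → side product (k = 0.0100 /min)
    target ⇌ isomer of the product (K = 0.640, k = 0.0900 /min)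

In the flask at 0.242 min, starting material had a half-life of 9.0 min towards quenched substrate, shorter than its 13 min towards target. In the flask at 25.0 min, the target step ran 2.7 times the quenching step, with 40% of the impurity left. In a neighbouring flask with 0.18 M of impurity, starting material of 9.10% against 13.4% scales the share to 0.0912, a slightly wider gap to solubility; that neighbour's solid stands at 50.7%, lower than the flask's 52.5%, and its target at 9.63%.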